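## Retrosynthetic overview

1. The cyclohexene is formed last by joining its benzylic C1 to its vinylic C2. The precursor is the acyclic N-acyloxyphthalimide 25, where C1 carries the activated carboxyl group and C2 a bromine held cis to the tether; a nickel-catalysed decarboxylative ring closure joins them.
2. Enabling feature: C1 of the cyclohexene sits on C6 of a 7-methoxycoumarin ring and bears one hydrogen, so it can be stored as an arylacetic acid carbon and released as a stabilised planar radical. The C2=C3 ring alkene is trisubstituted, so its cis geometry can be stored in a (Z)-alkenyl bromide.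
3. Acid 24 comes from an Ireland–Claisen rearrangement of arylacetate 21. This one step makes the C1–C6 bond, the quaternary C6 (R) and the (E)-styryl alkene by chirality transfer from the (R)-carbinol of 20.
4. Alcohol 20 comes from an asymmetric Nozaki–Hiyama–Kishi coupling of aldehyde 6 with dienyl halide 18. The C8 unit 18 is built by Normant carbocupration of propyne (Z end) and Negishi carboalumination (E end).
5. Ring order: the two coumarin pyranone rings first (Pechmann condensation; one bromocoumarin 5 feeds both aldehyde 6 and acid 9), the carbocycle last.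

Key step: step 13

Assumption: the sense of induction of the two chiral catalysts (steps 9 and 13) is fixed by choosing the ligand enantiomer; both enantiomers of each ligand are available.

## Route

Step 1
Reactants: 1 4-bromoresorcinol (4-bromobenzene-1,3-diol); 2 DL-malic acid
Product: 4 6-bromo-7-hydroxy-2H-chromen-2-one, via 3-oxopropanoic acid 3 (not isolated)
Conditions: conc. H2SO4, 110 °C
Reagents that add atoms: none
Why: Pechmann condensation, in which malic acid loses CO and water to give 3, which attacks the only ring position that is ortho to one hydroxyl and para to the other and then lactonises, so that bromine ends up at C6 and the free hydroxyl at C7.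

Step 2
Reactants: 4
Product: 5 6-bromo-7-methoxy-2H-chromen-2-one
Conditions: MeI, K2CO3, acetone, reflux
Reagents that add atoms: iodomethane, CI
Why: Williamson ether synthesis on the phenoxide, the only nucleophilic site of 4 under carbonate conditions.

Step 3
Reactants: 5
Product: 6 7-methoxy-2-oxo-2H-chromene-6-carbaldehyde
Conditions: Pd(OAc)2 (1 mol %), di(1-adamantyl)-n-butylphosphine, CO/H2 (1:1, 5 bar), TMEDA, toluene, 100 °C
Reagents that add atoms: carbon monoxide, [C-]#[O+]
Why: palladium-catalysed reductive carbonylation (formylation) of an aryl bromide, the acylpalladium being cleaved by hydrogen under neutral conditions that leave the lactone and its enoate alkene alone.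

Step 4
Reactants: 5; 7 (2-tert-butoxy-2-oxoethyl)zinc bromide (Reformatsky reagent)
Product: 8 tert-butyl 2-(7-methoxy-2-oxo-2H-chromen-6-yl)acetate
Conditions: Pd2(dba)3 (1 mol %), XPhos (4 mol %), THF, 60 °C
Reagents that add atoms: none
Why: Negishi-type coupling of a Reformatsky zinc enolate (base-free palladium-catalysed α-arylation of an ester), which the base-sensitive lactone should tolerate.

Step 5
Reactants: 8
Product: 9 2-(7-methoxy-2-oxo-2H-chromen-6-yl)acetic acid
Conditions: TFA, CH2Cl2, rt
Reagents that add atoms: none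
Why: acidolysis of the tert-butyl ester with loss of 2-methylpropene, conditions under which the coumarin and the aryl methyl ether are stable.

Step 6
Reactants: 10 (4-bromobut-1-yn-1-yl)trimethylsilane; 11 propyne
Product: 15 [(5Z)-6-bromo-5-methylhex-5-en-1-yn-1-yl]trimethylsilane, via Grignard reagent 12 (not isolated), via alkylcopper 13 (not isolated), via (Z)-alkenylcopper 14 (not isolated)
Conditions: Mg, Et2O; CuBr·SMe2, Et2O/Me2S, −45 °C; propyne, −25 °C; NBS, −40 → 0 °C
Reagents that add atoms: N-bromosuccinimide, O=C1CCC(=O)N1Br; in the intermediates only: magnesium, [Mg], and CuBr·SMe2, [Cu]Br.CSC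
Why: Normant carbocupration, a syn addition of the alkylcopper across propyne that puts copper on the terminal carbon cis to the new chain, followed by bromination with retention to give the (Z)-bromide; the silylated alkyne is not carbometalated.

Step 7
Reactants: 15
Product: 16 (1Z)-1-bromo-2-methylhex-1-en-5-yne
Conditions: K2CO3, MeOH, rt
Reagents that add atoms: none
Why: methoxide-induced protodesilylation of the alkynylsilane, which does not touch the alkenyl bromide.

Step 8
Reactants: 16
Product: 18 (1Z,5E)-1-bromo-6-iodo-2,5-dimethylhexa-1,5-diene, via (E)-alkenyldimethylalane 17 (not isolated)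
Conditions: Me3Al, Cp2ZrCl2 (25 mol %), CH2Cl2, 0 °C → rt; then I2, THF, −30 °C
Reagents that add atoms: trimethylaluminium, C[Al](C)C; iodine, II
Why: Negishi zirconium-catalysed carboalumination, a syn addition of methyl and aluminium with aluminium at the terminal carbon, then iodinolysis with retention to give the (E)-iodide; the alkenyl bromide is inert.

Step 9
Reactants: 6; 18
Product: 20 6-[(1R,2E,6Z)-7-bromo-1-hydroxy-3,6-dimethylhepta-2,6-dien-1-yl]-7-methoxy-2H-chromen-2-one, via trimethylsilyl ether 19 (not isolated)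
Conditions: CrCl2 (10 mol %), N-[2-(4-isopropyl-4,5-dihydrooxazol-2-yl)-6-methylphenyl]methanesulfonamide (12 mol %, enantiomer giving the 1R alcohol), proton sponge, NiCl2·(2,9-dimethyl-1,10-phenanthroline) (2 mol %), Mn, TMSCl, LiCl, MeCN, rt; then K2CO3, MeOH, 0 °C
Reagents that add atoms: chlorotrimethylsilane, C[Si](C)(C)Cl (silyl group of intermediate 19 only)
Why: catalytic asymmetric Nozaki–Hiyama–Kishi reaction, in which zerovalent nickel inserts into the C–I bond far faster than into the hindered C–Br bond, the alkenyl group passes to chromium with retention, and the ligand-bound trivalent alkenylchromium adds to one face of the aldehyde to set the (R)-carbinol without touching the lactones.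

Step 10
Reactants: 9; 20
Product: 21 (1R,2E,6Z)-7-bromo-1-(7-methoxy-2-oxo-2H-chromen-6-yl)-3,6-dimethylhepta-2,6-dien-1-yl 2-(7-methoxy-2-oxo-2H-chromen-6-yl)acetate
Conditions: DIC, DMAP (10 mol %), CH2Cl2, 0 °C
Reagents that add atoms: none
Why: Steglich esterification, which acylates at oxygen under neutral conditions so that the ionisable benzylic allylic carbinol keeps its configuration.

Step 11
Reactants: 21
Product: 24 (3R,6Z)-7-bromo-2-(7-methoxy-2-oxo-2H-chromen-6-yl)-3-[(E)-2-(7-methoxy-2-oxo-2H-chromen-6-yl)ethenyl]-3,6-dimethylhept-6-enoic acid (mixture of C2 epimers), via silyl ketene acetal 22 (not isolated), via trimethylsilyl ester 23 (not isolated)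
Conditions: LiN(SiMe3)2, TMSCl, Et3N, THF, −78 → 40 °C; then H2O
Reagents that add atoms: chlorotrimethylsilane, C[Si](C)(C)Cl (silyl group of intermediates 22 and 23 only)
Why: Ireland–Claisen rearrangement through a chair in which the aryl group on the carbinol carbon is equatorial (enforced by the cis methyl of the E alkene), so that the new styryl alkene is E and the quaternary centre is set as R by 1,3-chirality transfer, while the configuration at C2 is left open because that centre is erased in step 13.

Step 12
Reactants: 24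
Product: 25 1,3-dioxoisoindolin-2-yl (3R,6Z)-7-bromo-2-(7-methoxy-2-oxo-2H-chromen-6-yl)-3-[(E)-2-(7-methoxy-2-oxo-2H-chromen-6-yl)ethenyl]-3,6-dimethylhept-6-enoate (mixture of C2 epimers)
Conditions: N-hydroxyphthalimide, DIC, DMAP (cat.), CH2Cl2, rt
Reagents that add atoms: N-hydroxyphthalimide, ON1C(=O)c2ccccc2C1=O
Why: carbodiimide esterification to the redox-active ester, a standard activation of arylacetic acids that leaves all alkenes and the bromide unchanged.

Step 13
Reactants: 25
Product: 26 6-[(1S,6R)-6-[(E)-2-(7-methoxy-2-oxo-2H-chromen-6-yl)ethenyl]-3,6-dimethylcyclohex-2-en-1-yl]-7-methoxy-2H-chromen-2-one (CNP0415737.1)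
Conditions: NiBr2·diglyme (10 mol %), 2,2'-(cyclopropane-1,1-diyl)bis(3a,8a-dihydro-8H-indeno[1,2-d]oxazole) (11 mol %, matched enantiomer), tetrakis(dimethylamino)ethylene (TDAE), TMSBr, NaI, DMA (0.02 M), −7 °C
Reagents that add atoms: none
Why: Proposed new method: nickel, reduced by TDAE, inserts into the (Z)-alkenyl C–Br bond and passes one electron to the N-acyloxyphthalimide, which loses phthalimide anion and CO2 to leave a benzylic radical stabilised by the 7-methoxycoumarin ring; the tethered divalent alkenylnickel captures it and trivalent nickel releases the product by C(sp3)–C(sp2) reductive elimination, the closest known reaction type being the intermolecular nickel-catalysed enantioconvergent reductive coupling of benzylic N-hydroxyphthalimide esters with alkenyl bromides. The cyclohexene closes by joining the benzylic carbon to the bromine-bearing alkene carbon, with all six ring atoms from one chain and the alkene endocyclic, which requires the bromine cis to the tether as installed in step 6. The new stereocentre (1S, aryl trans to styryl and cis to methyl) arises from a planar radical, so both epimers of 25 converge and the configuration is set at nickel by the chiral bis(oxazoline) ligand, the neighbouring quaternary centre (methyl versus styryl, of similar size) adding only a small bias. Ring closure must outrun 1,2-shift of the styryl group in the radical, dimerisation and intermolecular coupling; capture by the nickel centre held in the same molecule and high dilution should secure this, and the mild organic reductant leaves both lactones, the styrene and the quaternary centre untouched.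

## Compound list

1 | 4-bromoresorcinol | Oc1ccc(Br)c(O)c1 | starting material
2 | DL-malic acid | OC(CC(=O)O)C(=O)O | starting material
3 | 3-oxopropanoic acid | O=CCC(=O)O | intermediate
4 | 6-bromo-7-hydroxy-2H-chromen-2-one | Oc1cc2oc(=O)ccc2cc1Br | intermediate
5 | 6-bromo-7-methoxy-2H-chromen-2-one | COc1cc2oc(=O)ccc2cc1Br | intermediate
6 | 7-methoxy-2-oxo-2H-chromene-6-carbaldehyde | COc1cc2oc(=O)ccc2cc1C=O | intermediate
7 | (2-tert-butoxy-2-oxoethyl)zinc bromide | CC(C)(C)OC(=O)C[Zn]Br | starting material
8 | tert-butyl 2-(7-methoxy-2-oxo-2H-chromen-6-yl)acetate | COc1cc2oc(=O)ccc2cc1CC(=O)OC(C)(C)C | intermediate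
9 | 2-(7-methoxy-2-oxo-2H-chromen-6-yl)acetic acid | COc1cc2oc(=O)ccc2cc1CC(=O)O | intermediate
10 | (4-bromobut-1-yn-1-yl)trimethylsilane | C[Si](C)(C)C#CCCBr | starting material
11 | propyne | CC#C | starting material
12 | [4-(trimethylsilyl)but-3-yn-1-yl]magnesium bromide | C[Si](C)(C)C#CCC[Mg]Br | intermediate
13 | [4-(trimethylsilyl)but-3-yn-1-yl]copper | C[Si](C)(C)C#CCC[Cu] | intermediate
14 | [(1Z)-2-methyl-6-(trimethylsilyl)hex-1-en-5-yn-1-yl]copper | C[Si](C)(C)C#CCC/C(C)=C\[Cu] | intermediate
15 | [(5Z)-6-bromo-5-methylhex-5-en-1-yn-1-yl]trimethylsilane | C[Si](C)(C)C#CCC/C(C)=C\Br | intermediate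
16 | (1Z)-1-bromo-2-methylhex-1-en-5-yne | C#CCC/C(C)=C\Br | intermediate
17 | [(1E,5Z)-6-bromo-2,5-dimethylhexa-1,5-dien-1-yl]dimethylalane | C[Al](C)/C=C(C)/CC/C(C)=C\Br | intermediate
18 | (1Z,5E)-1-bromo-6-iodo-2,5-dimethylhexa-1,5-diene | I/C=C(C)/CC/C(C)=C\Br | intermediate
19 | trimethylsilyl ether of 20 | C[Si](C)(C)O[C@@H](c1cc2ccc(=O)oc2cc1OC)/C=C(\C)CC/C(C)=C\Br | intermediate
20 | 6-[(1R,2E,6Z)-7-bromo-1-hydroxy-3,6-dimethylhepta-2,6-dien-1-yl]-7-methoxy-2H-chromen-2-one | O[C@@H](c1cc2ccc(=O)oc2cc1OC)/C=C(\C)CC/C(C)=C\Br | intermediate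
21 | (1R,2E,6Z)-7-bromo-1-(7-methoxy-2-oxo-2H-chromen-6-yl)-3,6-dimethylhepta-2,6-dien-1-yl 2-(7-methoxy-2-oxo-2H-chromen-6-yl)acetate | COc1cc2oc(=O)ccc2cc1CC(=O)O[C@@H](c1cc2ccc(=O)oc2cc1OC)/C=C(\C)CC/C(C)=C\Br | intermediate
22 | O-trimethylsilyl ketene acetal of 21 | COc1cc2oc(=O)ccc2cc1C=C(O[Si](C)(C)C)O[C@@H](c1cc2ccc(=O)oc2cc1OC)/C=C(\C)CC/C(C)=C\Br | intermediate
23 | trimethylsilyl ester of 24 | COc1cc2oc(=O)ccc2cc1/C=C/[C@@](C)(CC/C(C)=C\Br)C(c1cc2ccc(=O)oc2cc1OC)C(=O)O[Si](C)(C)C | intermediate
24 | (3R,6Z)-7-bromo-2-(7-methoxy-2-oxo-2H-chromen-6-yl)-3-[(E)-2-(7-methoxy-2-oxo-2H-chromen-6-yl)ethenyl]-3,6-dimethylhept-6-enoic acid, C2 epimers | COc1cc2oc(=O)ccc2cc1/C=C/[C@@](C)(CC/C(C)=C\Br)C(c1cc2ccc(=O)oc2cc1OC)C(=O)O | intermediate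
25 | 1,3-dioxoisoindolin-2-yl ester of 24, C2 epimers | COc1cc2oc(=O)ccc2cc1/C=C/[C@@](C)(CC/C(C)=C\Br)C(c1cc2ccc(=O)oc2cc1OC)C(=O)ON1C(=O)c2ccccc2C1=O | intermediate
26 | 6-[(1S,6R)-6-[(E)-2-(7-methoxy-2-oxo-2H-chromen-6-yl)ethenyl]-3,6-dimethylcyclohex-2-en-1-yl]-7-methoxy-2H-chromen-2-one | COc1cc2oc(=O)ccc2cc1/C=C/[C@@]1(C)CCC(C)=C[C@@H]1c1cc2ccc(=O)oc2cc1OC | target

## Step count and risks

Total steps: 13. Longest linear sequence: 8 steps (for example 10 → 15 → 16 → 18 → 20 → 21 → 24 → 25 → 26).

Steps most likely to fail: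

1. Step 13 (proposed new method). Insertion of nickel into the hindered (Z)-alkenyl bromide and capture of the neopentyl-type benzylic radical may be slow, so that protodecarboxylation, radical dimerisation, intermolecular coupling or poor control of the benzylic configuration take over. The fallback sets out from 24 and returns at 26, using known reactions only. Hydrodebromination of 24 (Pd(PPh3)4, HCO2H, Et3N, DMF, 60 °C) should give (3R)-2-(7-methoxy-2-oxo-2H-chromen-6-yl)-3-[(E)-2-(7-methoxy-2-oxo-2H-chromen-6-yl)ethenyl]-3,6-dimethylhept-6-enoic acid F1. Coupling with N-hydroxyphthalimide and DIC gives its 1,3-dioxoisoindolin-2-yl ester F2. The established intermolecular nickel-catalysed asymmetric reductive coupling of F2 with bromoethene (same nickel/bis(oxazoline) catalyst, TDAE) puts a vinyl group on the benzylic carbon to give 6-[(3S,4R)-4-[(E)-2-(7-methoxy-2-oxo-2H-chromen-6-yl)ethenyl]-4,7-dimethylocta-1,7-dien-3-yl]-7-methoxy-2H-chromen-2-one F3. Ring-closing metathesis of the vinyl and isopropenyl groups with the second-generation Hoveyda–Grubbs catalyst (CH2Cl2, 40 °C) then closes the cyclohexene to 26.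

2. Step 11. The amide base or the ester enolate may add to the lactone rings, the arylacetate enolate may be silylated at carbon, or the benzylic allylic C–O bond may ionise and erode the chirality transfer. The fallback sets out from 9 and 20 and returns at 24 through a Reformatsky–Claisen rearrangement, which makes the enolate reductively without amide base. Radical bromination of 9 (NBS, AIBN, PhCF3, 80 °C) should give 2-bromo-2-(7-methoxy-2-oxo-2H-chromen-6-yl)acetic acid F4. DIC/DMAP coupling with 20 gives (1R,2E,6Z)-7-bromo-1-(7-methoxy-2-oxo-2H-chromen-6-yl)-3,6-dimethylhepta-2,6-dien-1-yl 2-bromo-2-(7-methoxy-2-oxo-2H-chromen-6-yl)acetate F5. Zinc dust and TMSCl in MeCN (rt → 60 °C) convert F5 into ketene acetal 22, which rearranges through the same chair to 23 and gives 24 after hydrolysis.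

3. Step 9. Facial selectivity at the aryl aldehyde may be insufficient, or nickel may also activate the alkenyl bromide end. The fallback sets out from 18 and 6 and returns at 20 through a catalytic asymmetric alkenylzinc addition. Iodine–lithium exchange on 18 (t-BuLi, Et2O, −78 °C; the iodide exchanges much faster than the bromide) gives [(1E,5Z)-6-bromo-2,5-dimethylhexa-1,5-dien-1-yl]lithium F6. ZnBr2 converts it into [(1E,5Z)-6-bromo-2,5-dimethylhexa-1,5-dien-1-yl]zinc bromide F7. F7 adds to 6 under ligand-accelerated catalysis by 3-exo-morpholinoisoborneol (enantiomer giving the 1R alcohol, toluene, 0 °C) to give 20 after aqueous NH4Cl.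

Further compounds
F1 | step 13 | (3R)-2-(7-methoxy-2-oxo-2H-chromen-6-yl)-3-[(E)-2-(7-methoxy-2-oxo-2H-chromen-6-yl)ethenyl]-3,6-dimethylhept-6-enoic acid, C2 epimers | COc1cc2oc(=O)ccc2cc1/C=C/[C@@](C)(CCC(C)=C)C(c1cc2ccc(=O)oc2cc1OC)C(=O)O
F2 | step 13 | 1,3-dioxoisoindolin-2-yl ester of F1 | COc1cc2oc(=O)ccc2cc1/C=C/[C@@](C)(CCC(C)=C)C(c1cc2ccc(=O)oc2cc1OC)C(=O)ON1C(=O)c2ccccc2C1=O
F3 | step 13 | 6-[(3S,4R)-4-[(E)-2-(7-methoxy-2-oxo-2H-chromen-6-yl)ethenyl]-4,7-dimethylocta-1,7-dien-3-yl]-7-methoxy-2H-chromen-2-one | COc1cc2oc(=O)ccc2cc1/C=C/[C@@](C)(CCC(C)=C)[C@@H](c1cc2ccc(=O)oc2cc1OC)C=C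
F4 | step 11 | 2-bromo-2-(7-methoxy-2-oxo-2H-chromen-6-yl)acetic acid | COc1cc2oc(=O)ccc2cc1C(Br)C(=O)O
F5 | step 11 | (1R,2E,6Z)-7-bromo-1-(7-methoxy-2-oxo-2H-chromen-6-yl)-3,6-dimethylhepta-2,6-dien-1-yl 2-bromo-2-(7-methoxy-2-oxo-2H-chromen-6-yl)acetate | COc1cc2oc(=O)ccc2cc1C(Br)C(=O)O[C@@H](c1cc2ccc(=O)oc2cc1OC)/C=C(\C)CC/C(C)=C\Br
F6 | step 9 | [(1E,5Z)-6-bromo-2,5-dimethylhexa-1,5-dien-1-yl]lithium | [Li]/C=C(C)/CC/C(C)=C\Br
F7 | step 9 | [(1E,5Z)-6-bromo-2,5-dimethylhexa-1,5-dien-1-yl]zinc bromide | Br[Zn]/C=C(C)/CC/C(C)=C\Br
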